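## The problem

The target is a dearomatised acylphloroglucinol in which ring A (C1 ketone, C2, C3, C4, C5 enol, C6) is fused across C3–O and C4–C(=O) to a trans-2,3-dimethyldihydropyranone (ring B: O1', C2', C3', C4'), C2 carries an (S)-CH(Ph)CH2CO2H chain, and C6 is an (R)-configured quaternary carbon bearing a prenyl group and a CH2 link to a cis-1,3-disubstituted 2,2-dimethylcyclobutane, which is ring-cleaved (1S,5S)-α-pinene. The six stereocentres fall into four groups (the cyclobutane pair, the ring-B pair, the benzylic carbon and C6) that are too far apart to control one another, so each group needs its own source of chirality. Only within ring B does one centre help the other, because the C3' methyl group settles trans to the C2' methyl group by equilibration. The isopropenyl group sits on a cyclobutane next to a quaternary carbon, so protonation would give a cyclobutylcarbinyl cation and ring expansion; strong Brønsted or Lewis acids, hydrogenation and hot dealkylating reagents are therefore excluded. The β-aryloxy ketone of ring B can lose its stereocentres by enolisation or retro-oxa-Michael opening, and the enolised triketone can suffer retro-Claisen cleavage under forcing base. Before C6 is prenylated, ring A is an aromatic phloroglucinol with oxygen on C1, C3 and C5, one CH2R group on C6 and hydrogen on C2 and C4. This is the substitution pattern of a vinylketene/alkoxyalkyne benzannulation: C5–O from the ketene carbonyl, C1–O and the C6 substituent from a 3-alkoxy-4-alkylcyclobutenone, and C3–O from an ynol ether. In that arene C2 and C4 differ only through the groups on O1 and O5, so making these alike removes any need for regiocontrol when ring B is closed.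

## Retrosynthesis

Ring-A atoms are numbered C1–C6 as above. Systematic names of chromanones use chroman numbering (ring-A C5, C6, C1, C2 = chroman C5, C6, C7, C8).

**C6–prenyl.** Target 44 is traced to its methyl ester 43, and 43 to the aromatic diphenol 42 by cutting the C6–prenyl bond. Cutting the prenyl group and not the cyclobutylmethyl group keeps the costly chiral substituent on the arene from the start and removes the only quaternary stereocentre. The forward reaction is a dearomative C-allylation at the carbon between two phenolic oxygens. It must prefer carbon over oxygen, the unsubstituted allyl terminus, and one face of ring A. Both O1–H and O5–H are free in 42, so the product is a stabilised enolised triketone. With O1 locked in a lactone the product would be a far less favourable cross-conjugated dienone. The acid is carried as a methyl ester so that it neither competes for the allyl electrophile nor relactonises.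

**Benzylic C–phenyl.** Ester 42 comes from dihydrocoumarin 41 by methanolysis, and 41 from coumarin 40 by cutting the C–Ph bond. This cut is preferred to the C2–CH bond because a coumarin is a cyclic, Z-locked acceptor, for which rhodium-catalysed asymmetric addition of arylboronic acids is reliable. An asymmetric attack of ring A on a cinnamate has no such standing. The catalyst alone must set the (S)-centre.

**Pyranone ring.** Coumarin 40 is cut at C2–CH= and O1–C(=O), giving propiolate 39 and then dihydroxychromanone 38. In 38, C2 is the only free arene carbon and O1–H the only non-chelated hydroxyl, so esterification and gold-catalysed hydroarylation need no protecting group.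

**Ring B.** Chromanone 38 comes from its bis-ether 37, which is cut at the aryl–acyl bond C4–C4' to give acid 35. Both phenolic oxygens of 35 carry the same 2-(trimethylsilyl)ethyl group, so C2 and C4 are equivalent and the acylation has one possible product. The forward step must acylate a trialkoxybenzene without letting acid reach the isopropenyl group. Acid 35 comes from alcohol 33, trityl ether 32 and phenol 31 by routine changes. The phenol of 31 is etherified before oxidation because electron-rich phenols do not survive oxoammonium or iodine oxidants.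

**Ring A (key disconnection).** Phenol 31 is cut at C4–C5, C2–C3 and C5–C6 into cyclobutenone 17 and ynol ether 26. No other cut removes a whole ring and places three different oxygens and one alkyl group by construction instead of by aromatic substitution rules. Two spectator groups are chosen with the later steps in mind:
- An ethyl ether on C1 would be the simplest choice. An aryl ethyl ether, however, yields only to boron halides or hot thiolate, which the isopropenylcyclobutane or the chromanone would not survive. A 2-(trimethylsilyl)ethyl ether is made the same way and falls to fluoride.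
- The primary hydroxyl of 26 is a trityl ether. A 1,3-related silyl ether would migrate to the potassium alkoxide used to make the ynol ether.

**Cyclobutenone.** Compound 17 is cut across its four-membered ring into ketene 16 (from acid 8) and alkoxyacetylene 14 (from alcohol 9 and trichloroethylene 10). Acid 8 goes back through alcohol 6, diene 4 and keto aldehyde 3 to (−)-α-pinene 1. Ozonolysis of 1 delivers both ring stereocentres, the gem-dimethyl group and both appendages in one step. The forward cycloaddition must outrun ketene dimerisation, which an excess of 14 should secure.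

**Ynol ether.** Compound 26 comes from alcohol 22 and 10 through a dichlorovinyl ether. Alcohol 22 comes from diol 21, anti-ester 20 and ethyl (R)-3-hydroxybutanoate 18. The chelated dianion alkylation sets the second stereocentre and gives both ring-B methyl groups at their final oxidation level. The forward sequence must leave the carbinol C–O bond intact, so that both stereocentres pass unchanged into ring B.

## Roads not taken

**Alternative 1:** The cyclobutane itself is cut, across the two ring bonds that join the gem-dimethyl carbon and the carbonyl carbon to a terminal alkene. Forward, the chiral isobutyramide A3, the amide of a C2-symmetric trans-2,5-dimethylpyrrolidine (whichever enantiomer leads to the 1S cyclobutanone), is turned into its keteniminium salt (triflic anhydride, hindered pyridine), which adds across the C=C of ethyl pent-4-enoate A2. Hydrolysis of the cyclobutaniminium salt gives the cyclobutanone A1, ethyl 3-[(1S)-2,2-dimethyl-3-oxocyclobutyl]propanoate.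
- Merits: A1 already has the three-carbon acid chain that ketene 16 needs, so hydroboration and oxidation disappear. Its enantiomeric purity is set by an auxiliary and not by the grade of a terpene.
- Weak points: A1 has a ketone where the target has CH–isopropenyl. Turning C=O into a cis-configured CH–C(CH3)=CH2 needs homologation to an acetyl group, control of a new ring stereocentre and a methylenation, about four steps. Face selectivity of intermolecular keteniminium additions to unactivated monosubstituted alkenes is also moderate.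
- Comparison: this road is better in oxidation-state economy of the chain and in independence from pinene. The chosen plan sets against this four routine steps from 1 to acid 8, with both ring stereocentres and the isopropenyl precursor already in place.

**Alternative 2:** Ring A is cut at C1–C2. The precursor A5 is a dihydropyranone in which ring B is complete. Its C3 carries the CH2–CH(Ph)CH2CO2CH2CH2SiMe3 chain, and its C4 carries an acyl group ending in a quaternary malonate-type methyl ester with the prenyl and cyclobutylmethyl groups. Base removes the vinylogously acidic proton of the C2 methylene and the carbanion closes ring A on the ester (vinylogous Dieckmann). The product A4 is the 2-(trimethylsilyl)ethyl ester of the target, one fluoride step from 44.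
- Merits: there is no aromatic intermediate and hence no dearomatisation. C6 is set before ring closure and cannot be scrambled by it. The end-game is one step.
- Weak points: C6 must be made as an acyclic quaternary stereocentre with two sterically similar CH2R groups between two carbonyls, for which no general asymmetric alkylation exists. The β-keto ester with a quaternary α-carbon invites retro-Claisen cleavage under the cyclisation conditions. Deprotonation must choose the C2 methylene over C3'–H, and the resulting enolate threatens ring B by retro-oxa-Michael opening.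
- Comparison: in principle this road treats C6 better than the chosen plan, whose step 21 is its least precedented step. The chosen plan sets against it a catalyst acting on a flat arene with two very different flanks, a fallback that is known chemistry, and a ring A assembled from two simple chiral fragments in one operation.

**Alternative 3:** Ring B is cut at C4'–C3'. The precursor A7 has an aldehyde on C4 and an (E)-enoate tethered through O3, whose secondary ether carbon would be taken from a hydroxy acid of the chiral pool. A triazolium-derived carbene turns the aldehyde into a Breslow intermediate that adds to the β-carbon of the enoate (intramolecular Stetter reaction). This gives the trans-2-methyl-3-(ethoxycarbonylmethyl)chromanone A6.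
- Merits: the closure of ring B is neutral and organocatalytic, gentler on the isopropenylcyclobutane than the acylation of step 15. The source of C2' is cheap.
- Weak points: A6 has CH2CO2Et where the target has a methyl group, so hydrolysis and reductive decarboxylation must follow. The two methyl ethers on ring A call for the forcing dealkylation that this molecule does not tolerate. The γ-aryloxy enoate of A7 can eliminate phenoxide. Ring A, with its cyclobutylmethyl group and the C4 aldehyde, would have to be built by substitution of a phloroglucinol, with the attendant regiochemical problems.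
- Comparison: for the ring-B closure itself this road is milder and as short. The chosen plan answers with an acylation at −78 °C with a proton trap. It gains by bringing in both ring-B methyl groups at the right oxidation level and by forming ring A without aromatic substitution.

Key step: step 11

## Route

Assumption: (−)-α-pinene of high enantiomeric purity is used, the target is treated as the keto/enol tautomer drawn in its SMILES, and the sense of induction in steps 19 and 21 is assigned by analogy, the ligand antipode being used if it proves opposite.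

Abbreviations: Cb = cis-2,2-dimethyl-3-(prop-1-en-2-yl)cyclobutyl with ring carbons configured as in 1 (C3 is S; C1 is S in 4–8 and 15, R in 16, 17 and 27–44). TMSE = 2-(trimethylsilyl)ethyl. Tr = triphenylmethyl.

Step 1
Reactants: 1 (1S,5S)-(−)-α-pinene
Product: 3 2-[(1R,3R)-3-acetyl-2,2-dimethylcyclobutyl]acetaldehyde (cis-pinonaldehyde), via ozonide 2 (not isolated)
Conditions: O3, CH2Cl2, −78 °C; then Me2S, −78 → 20 °C
Reagents that add atoms: ozone, [O-][O+]=O
Why: Ozonolysis with reductive work-up cleaves the only C=C; the two ring stereocentres are not touched, so the cis relation and absolute configuration of pinene are carried over.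

Step 2
Reactants: 3 cis-pinonaldehyde
Product: 4 (1S,3S)-2,2-dimethyl-1-(prop-2-en-1-yl)-3-(prop-1-en-2-yl)cyclobutane
Conditions: Ph3PCH3Br, KOtBu, THF, 0 → 20 °C
Reagents that add atoms: methyltriphenylphosphonium bromide, C[P+](c1ccccc1)(c1ccccc1)c1ccccc1.[Br-]
Why: Double Wittig methylenation of aldehyde and methyl ketone; the lithium-free ylide at low temperature should olefinate faster than it enolises the ketone, whose α-carbon is a ring stereocentre.

Step 3
Reactants: 4 diene
Product: 6 3-[(1S,3S)-Cb]propan-1-ol, via trialkylborane 5 (not isolated)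
Conditions: Sia2BH (from BH3·SMe2, 2-methyl-2-butene), THF, 0 °C; then NaOH, H2O2, 0 → 20 °C
Reagents that add atoms: hydrogen peroxide, OO
Why: Anti-Markovnikov hydroboration–oxidation; disiamylborane reacts much faster with the monosubstituted allyl C=C than with the 1,1-disubstituted isopropenyl group, which is further shielded by the neighbouring quaternary carbon.

Step 4
Reactants: 6 alcohol
Product: 8 3-[(1S,3S)-Cb]propanoic acid, via aldehyde 7 (not isolated)
Conditions: TEMPO (cat.), PhI(OAc)2, MeCN/H2O, 20 °C
Reagents that add atoms: water, O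
Why: Oxoammonium oxidation to the aldehyde, whose hydrate is oxidised on to the acid; the medium is only weakly acidic and should leave the isopropenyl group alone.

Step 5
Reactants: 9 2-(trimethylsilyl)ethanol; 10 trichloroethylene
Product: 14 [2-(ethynyloxy)ethyl]trimethylsilane, via dichlorovinyl ether 11 (not isolated), via chloroethynyl ether 12 (not isolated), via lithium acetylide 13 (not isolated)
Conditions: KH, THF, 0 °C; 10, −50 → 20 °C; then n-BuLi, −78 → −40 °C; MeOH, −78 °C
Reagents that add atoms: none
Why: Alkoxyacetylene synthesis by addition of the alkoxide to dichloroacetylene formed in situ, then elimination and chlorine–lithium exchange with n-BuLi and protonation; the potassium alkoxide is kept cold to avoid Peterson-type loss of ethene.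

Step 6
Reactants: 8 acid; 14 TMSE ethynyl ether
Product: 17 4-{[(1R,3S)-Cb]methyl}-3-[2-(trimethylsilyl)ethoxy]cyclobut-2-en-1-one (both C4 epimers), via acid chloride 15 (not isolated), via ketene 16 (not isolated)
Conditions: Me2C=C(Cl)NMe2, CH2Cl2, 0 → 20 °C; then 14 (excess), Et3N, Et2O, 20 °C
Reagents that add atoms: none
Why: The α-chloroenamine makes the acid chloride without HCl; dehydrochlorination gives the alkylketene, which adds the ynol ether [2+2] with the nucleophilic CH terminus on the ketene carbonyl carbon, the known route to 4-alkyl-3-alkoxycyclobutenones. The unactivated isopropenyl group cannot compete with the ynol ether.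

Step 7
Reactants: 18 ethyl (R)-3-hydroxybutanoate
Product: 20 ethyl (2R,3R)-3-hydroxy-2-methylbutanoate, via dilithium alkoxide enolate 19 (not isolated)
Conditions: LiN(iPr)2 (2.2 equiv), THF, −50 → −20 °C; MeI, DMPU, −78 → 0 °C
Reagents that add atoms: iodomethane, CI
Why: Fráter–Seebach alkylation; the dianion is a six-membered lithium chelate and iodomethane enters anti to the C3 methyl group, giving the anti (2R,3R) ester.

Step 8
Reactants: 20 anti ester
Product: 21 (2S,3R)-2-methylbutane-1,3-diol
Conditions: LiAlH4, THF, 0 → 20 °C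
Reagents that add atoms: none
Why: Ester reduction; neither stereocentre is involved (the descriptor at C2 changes only through CIP ranking).

Step 9
Reactants: 21 diol
Product: 22 (2R,3S)-3-methyl-4-(trityloxy)butan-2-ol
Conditions: TrCl, Et3N, DMAP (cat.), CH2Cl2, 20 °C
Reagents that add atoms: trityl chloride, ClC(c1ccccc1)(c1ccccc1)c1ccccc1
Why: Tritylation is selective for the primary hydroxyl on steric grounds; unlike a silyl group, trityl cannot migrate to the secondary alkoxide in step 10.

Step 10
Reactants: 22 trityl ether alcohol; 10 trichloroethylene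
Product: 26 [(2S,3R)-3-(ethynyloxy)-2-methylbutoxy]triphenylmethane, via dichlorovinyl ether 23 (not isolated), via chloroethynyl ether 24 (not isolated), via lithium acetylide 25 (not isolated)
Conditions: KH, THF, 0 °C; 10, −50 → 20 °C; then n-BuLi, −78 → −40 °C; MeOH, −78 °C
Reagents that add atoms: none
Why: Same alkoxyacetylene synthesis as step 5, well established for secondary alcohols; the C–O bond of the carbinol is not broken, so both stereocentres are retained. The product is kept cold because secondary-alkyl ynol ethers fragment (retro-ene) on heating.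

Step 11
Reactants: 17 cyclobutenone; 26 chiral ynol ether
Product: 31 2-{[(1R,3S)-Cb]methyl}-5-{[(2R,3S)-3-methyl-4-(trityloxy)butan-2-yl]oxy}-3-[2-(trimethylsilyl)ethoxy]phenol, via vinylketene 27 (not isolated), via vinylcyclobutenone 28 (not isolated), via dienylketene 29 (not isolated), via cyclohexadienone 30 (not isolated)
Conditions: hν (300 nm), ClCH2CH2Cl, 20 °C; then 80 °C
Reagents that add atoms: none
Why: Irradiation opens 17 by 4π electrocyclic ring opening to vinylketene 27; the C4 stereocentre of 17 is destroyed, so both epimers converge. The ketene C=C adds ynol ether 26 [2+2]: the nucleophilic CH terminus bonds to the ketene carbonyl carbon (C4–C5) and the oxygen-bearing alkyne carbon to the ketene α-carbon (C2–C3), giving 28. Warming opens 28 (4π) to dienylketene 29, which closes ring A by a thermal disrotatory 6π electrocyclisation (C5–C6), and dienone 30 tautomerises to the phenol. The closest known reaction type is the Danheiser benzannulation of cyclobutenones with alkoxy- and siloxyacetylenes, including its photochemical variant. No stereocentre is formed and the four existing ones lie outside the reacting π system. The step needs regioselectivity, which the polarisation of the ynol ether secures, and chemoselectivity over the isopropenyl group, which cannot compete with an ynol ether for a ketene. Running the first stage at 20 °C keeps 26 below the temperature of its retro-ene fragmentation; heat is applied only after 26 has been consumed.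

Step 12
Reactants: 31 phenol; 9 2-(trimethylsilyl)ethanol
Product: 32 1,3-bis[2-(trimethylsilyl)ethoxy]-2-{[(1R,3S)-Cb]methyl}-5-{[(2R,3S)-3-methyl-4-(trityloxy)butan-2-yl]oxy}benzene
Conditions: PPh3, DIAD, THF, 0 → 20 °C
Reagents that add atoms: none
Why: Mitsunobu etherification of the phenol with a primary alcohol; it removes the free phenol before the oxidation of step 14 and makes O1 and O5 identical, so that C2 and C4 become equivalent for step 15.

Step 13
Reactants: 32 trityl ether
Product: 33 (2S,3R)-3-(3,5-bis[2-(trimethylsilyl)ethoxy]-4-{[(1R,3S)-Cb]methyl}phenoxy)-2-methylbutan-1-ol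
Conditions: CSA (cat.), MeOH/CH2Cl2, 0 → 20 °C
Reagents that add atoms: none
Why: Acid-catalysed solvolysis through the trityl cation, captured by methanol; catalytic sulfonic acid in cold methanol should not protonate a 1,1-disubstituted alkene at a useful rate and leaves aryl alkyl ethers intact.

Step 14
Reactants: 33 primary alcohol
Product: 35 (2R,3R)-3-(3,5-bis[2-(trimethylsilyl)ethoxy]-4-{[(1R,3S)-Cb]methyl}phenoxy)-2-methylbutanoic acid, via aldehyde 34 (not isolated)
Conditions: TEMPO (cat.), PhI(OAc)2, MeCN/aq. phosphate buffer (pH 7), 20 °C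
Reagents that add atoms: water, O
Why: Same oxidation as step 4; passing straight through the aldehyde hydrate avoids holding the β-aryloxy aldehyde under base, where it could epimerise or eliminate the phenoxide.

Step 15
Reactants: 35 acid
Product: 37 (2R,3R)-2,3-dimethyl-6-{[(1R,3S)-Cb]methyl}-5,7-bis[2-(trimethylsilyl)ethoxy]chroman-4-one, via acid chloride 36 (not isolated)
Conditions: Me2C=C(Cl)NMe2, CH2Cl2, 0 °C; then SnCl4, 2,6-di-tert-butyl-4-methylpyridine, CH2Cl2, −78 °C
Reagents that add atoms: none
Why: Intramolecular Friedel–Crafts acylation of a trialkoxybenzene closes ring B (C4–C4'); the two carbons ortho to the side-chain oxygen of 35 are equivalent, so either gives the same chromanone. The hindered pyridine traps HCl before it can reach the isopropenyl group, and the ring-B stereocentres are not involved.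

Step 16
Reactants: 37 bis-ether
Product: 38 (2R,3R)-5,7-dihydroxy-2,3-dimethyl-6-{[(1R,3S)-Cb]methyl}chroman-4-one
Conditions: Bu4NF, THF, 0 → 45 °C
Reagents that add atoms: none
Why: Fluoride attacks silicon and expels each phenoxide with loss of ethene; both leaving groups are acyl-stabilised phenoxides, which makes these aryl ethers fluoride-labile. The phenoxide form disfavours enolisation at C3'.

Step 17
Reactants: 38 dihydroxychromanone
Product: 39 (2R,3R)-5-hydroxy-2,3-dimethyl-6-{[(1R,3S)-Cb]methyl}-4-oxochroman-7-yl prop-2-ynoate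
Conditions: propiolic acid, DCC, CH2Cl2, 0 °C
Reagents that add atoms: propiolic acid, C#CC(=O)O
Why: Carbodiimide esterification without DMAP; O7–H (ring-A O1) is free, whereas O5–H is hydrogen-bonded to the ketone and flanked by two substituents, so monoacylation should occur at O7.

Step 18
Reactants: 39 aryl propiolate
Product: 40 coumarin: (2R,3R)-5-hydroxy-2,3-dimethyl-6-{[(1R,3S)-Cb]methyl}chroman-4-one fused at O7 and C8 to a pyran-2-one ring (O7–C(=O)–CH=CH–C8)
Conditions: [Au(JohnPhos)(NCMe)]SbF6 (5 mol %), CH2Cl2, 20 °C
Reagents that add atoms: none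
Why: Monovalent gold activates the alkyne for 6-endo attack by the only free arene carbon (C8, ortho to the ester oxygen and para to O5); protodeauration gives the coumarin, the known intramolecular hydroarylation of aryl propiolates.

Step 19
Reactants: 40 coumarin
Product: 41 dihydrocoumarin: (2R,3R)-5-hydroxy-2,3-dimethyl-6-{[(1R,3S)-Cb]methyl}chroman-4-one fused at O7 and C8 to a 3,4-dihydropyran-2-one ring with an (S)-CH(Ph) carbon on C8 (O7–C(=O)–CH2–CH(Ph)–C8)
Conditions: Rh(acac)(C2H4)2 (3 mol %), (S)-SEGPHOS, PhB(OH)2, dioxane/H2O, 60 °C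
Reagents that add atoms: phenylboronic acid, OB(O)c1ccccc1
Why: Hayashi–Miyaura asymmetric 1,4-addition: the phenyl complex of monovalent rhodium inserts the coumarin C=C on the face left open by the bisphosphine and water protonates the rhodium enolate. With simple coumarins the (R)-ligand gives (R)-4-aryl lactones; the CIP ranking at the new centre is the same here, so the (S)-ligand is chosen, and the centre is too remote from the others to feel them.

Step 20
Reactants: 41 dihydrocoumarin
Product: 42 methyl (3S)-3-[(2R,3R)-5,7-dihydroxy-2,3-dimethyl-6-{[(1R,3S)-Cb]methyl}-4-oxochroman-8-yl]-3-phenylpropanoate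
Conditions: K2CO3 (cat.), MeOH, 0 → 20 °C
Reagents that add atoms: methanol, CO
Why: Base-catalysed transesterification of the aryl lactone, an activated ester; it frees O7–H for the dearomatisation and masks the acid. The crude ester is used at once to avoid relactonisation.

Step 21
Reactants: 42 diphenol ester
Product: 43 methyl (3S)-3-[(2R,3R,6R)-6-{[(1R,3S)-Cb]methyl}-5-hydroxy-2,3-dimethyl-6-(3-methylbut-2-en-1-yl)-4,7-dioxo-3,4,6,7-tetrahydro-2H-chromen-8-yl]-3-phenylpropanoate
Conditions: Pd2(dba)3·CHCl3 (2.5 mol %), (R,R)-DACH-phenyl Trost ligand, tert-butyl prenyl carbonate, THF, 0 → 20 °C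
Reagents that add atoms: tert-butyl 3-methylbut-2-en-1-yl carbonate, CC(C)=CCOC(=O)OC(C)(C)C
Why: Proposed new method: zerovalent palladium ionises the carbonate to a π-prenyl palladium cation and tert-butoxide, which deprotonates 42; O-prenylation of the acidic phenols is reversible under palladium, whereas attack of C6 (the carbon between two oxygens) on the unsubstituted allyl terminus is irreversible and gives the enolised triketone; the chiral pocket must tell the C1 flank (bulky benzylic chain) from the C5 flank (chelated acyl) and so sets C6, assumed R with the (R,R)-ligand; closest known reaction types are the palladium-catalysed dearomative allylation of acylphloroglucinols with achiral ligands, the asymmetric allylic dearomatisation of naphthols with Trost ligands and the asymmetric linear prenylation of oxindoles.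

Step 22
Reactants: 43 methyl ester
Product: 44 (3S)-3-[(2R,3R,6R)-6-{[(1R,3S)-Cb]methyl}-5-hydroxy-2,3-dimethyl-6-(3-methylbut-2-en-1-yl)-4,7-dioxo-3,4,6,7-tetrahydro-2H-chromen-8-yl]-3-phenylpropanoic acid
Conditions: LiOH, THF/H2O, 0 → 20 °C; then aq. HCl to pH 3, 0 °C
Reagents that add atoms: lithium hydroxide, [Li+].[OH-]
Why: Saponification; the enolised triketone is present as its anion, which shields C3' and C6 from base, and cold dilute acid on work-up spares both alkenes.

## Compound list

1 | (1S,5S)-(−)-α-pinene | CC1=CC[C@H]2C[C@@H]1C2(C)C | starting material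
2 | α-pinene secondary ozonide (1,2,4-trioxolane across former C2=C3, mixture at the two acetal carbons) | CC12OOC(C[C@H]3C[C@@H]1C3(C)C)O2 | intermediate
3 | 2-[(1R,3R)-3-acetyl-2,2-dimethylcyclobutyl]acetaldehyde | CC(=O)[C@@H]1C[C@H](CC=O)C1(C)C | intermediate
4 | (1S,3S)-2,2-dimethyl-1-(prop-2-en-1-yl)-3-(prop-1-en-2-yl)cyclobutane | C=C(C)[C@@H]1C[C@H](CC=C)C1(C)C | intermediate
5 | {3-[(1S,3S)-Cb]propyl}bis(3-methylbutan-2-yl)borane | C=C(C)[C@@H]1C[C@H](CCCB(C(C)C(C)C)C(C)C(C)C)C1(C)C | intermediate
6 | 3-[(1S,3S)-Cb]propan-1-ol | C=C(C)[C@@H]1C[C@H](CCCO)C1(C)C | intermediate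
7 | 3-[(1S,3S)-Cb]propanal | C=C(C)[C@@H]1C[C@H](CCC=O)C1(C)C | intermediate
8 | 3-[(1S,3S)-Cb]propanoic acid | C=C(C)[C@@H]1C[C@H](CCC(=O)O)C1(C)C | intermediate
9 | 2-(trimethylsilyl)ethanol | C[Si](C)(C)CCO | starting material
10 | trichloroethylene | ClC=C(Cl)Cl | starting material
11 | (E)-1,2-dichlorovinyl 2-(trimethylsilyl)ethyl ether | Cl/C=C(/Cl)OCC[Si](C)(C)C | intermediate
12 | chloroethynyl 2-(trimethylsilyl)ethyl ether | ClC#COCC[Si](C)(C)C | intermediate
13 | lithium [2-(trimethylsilyl)ethoxy]ethynide | [Li]C#COCC[Si](C)(C)C | intermediate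
14 | [2-(ethynyloxy)ethyl]trimethylsilane | C#COCC[Si](C)(C)C | intermediate
15 | 3-[(1S,3S)-Cb]propanoyl chloride | C=C(C)[C@@H]1C[C@H](CCC(=O)Cl)C1(C)C | intermediate
16 | 3-[(1R,3S)-Cb]prop-1-en-1-one (ketene) | C=C(C)[C@@H]1C[C@H](CC=C=O)C1(C)C | intermediate
17 | 4-{[(1R,3S)-Cb]methyl}-3-[2-(trimethylsilyl)ethoxy]cyclobut-2-en-1-one, both C4 epimers | C=C(C)[C@@H]1C[C@H](CC2C(=O)C=C2OCC[Si](C)(C)C)C1(C)C | intermediate
18 | ethyl (R)-3-hydroxybutanoate | CCOC(=O)C[C@@H](C)O | starting material
19 | dilithium alkoxide enolate of ethyl (R)-3-hydroxybutanoate | [Li+].[Li+].[O-]/C(OCC)=C\[C@@H](C)[O-] | intermediate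
20 | ethyl (2R,3R)-3-hydroxy-2-methylbutanoate | CCOC(=O)[C@H](C)[C@@H](C)O | intermediate
21 | (2S,3R)-2-methylbutane-1,3-diol | OC[C@H](C)[C@@H](C)O | intermediate
22 | (2R,3S)-3-methyl-4-(trityloxy)butan-2-ol | O[C@H](C)[C@@H](C)COC(c1ccccc1)(c1ccccc1)c1ccccc1 | intermediate
23 | {(2S,3R)-3-[(E)-1,2-dichlorovinyloxy]-2-methylbutoxy}triphenylmethane | Cl/C=C(/Cl)O[C@H](C)[C@@H](C)COC(c1ccccc1)(c1ccccc1)c1ccccc1 | intermediate
24 | {(2S,3R)-3-[(chloroethynyl)oxy]-2-methylbutoxy}triphenylmethane | ClC#CO[C@H](C)[C@@H](C)COC(c1ccccc1)(c1ccccc1)c1ccccc1 | intermediate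
25 | lithium {[(2R,3S)-3-methyl-4-(trityloxy)butan-2-yl]oxy}ethynide | [Li]C#CO[C@H](C)[C@@H](C)COC(c1ccccc1)(c1ccccc1)c1ccccc1 | intermediate
26 | [(2S,3R)-3-(ethynyloxy)-2-methylbutoxy]triphenylmethane | C#CO[C@H](C)[C@@H](C)COC(c1ccccc1)(c1ccccc1)c1ccccc1 | intermediate
27 | vinylketene, 5-[(1R,3S)-Cb]-3-[2-(trimethylsilyl)ethoxy]penta-1,3-dien-1-one (chain trans to the ketene carbon) | C=C(C)[C@@H]1C[C@H](C/C=C(OCC[Si](C)(C)C)/C=C=O)C1(C)C | intermediate
28 | vinylcyclobutenone: 3-{[(2R,3S)-3-methyl-4-(trityloxy)butan-2-yl]oxy}cyclobut-2-en-1-one bearing at C4 the 3-[(1R,3S)-Cb]-1-[2-(trimethylsilyl)ethoxy]prop-1-en-1-yl group (both epimers at the ring CH) | C=C(C)[C@@H]1C[C@H](C/C=C(OCC[Si](C)(C)C)/C2C(=O)C=C2O[C@H](C)[C@@H](C)COC(c3ccccc3)(c3ccccc3)c3ccccc3)C1(C)C | intermediate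
29 | dienylketene: 7-[(1R,3S)-Cb]-3-{[(2R,3S)-3-methyl-4-(trityloxy)butan-2-yl]oxy}-5-[2-(trimethylsilyl)ethoxy]hepta-1,3,5-trien-1-one | C=C(C)[C@@H]1C[C@H](C/C=C(OCC[Si](C)(C)C)/C=C(\C=C=O)O[C@H](C)[C@@H](C)COC(c2ccccc2)(c2ccccc2)c2ccccc2)C1(C)C | intermediate
30 | cyclohexa-2,4-dienone: 6-{[(1R,3S)-Cb]methyl}-3-{[(2R,3S)-3-methyl-4-(trityloxy)butan-2-yl]oxy}-5-[2-(trimethylsilyl)ethoxy]cyclohexa-2,4-dien-1-one (keto tautomer of the phenol) | C=C(C)[C@@H]1C[C@H](CC2C(=O)C=C(O[C@H](C)[C@@H](C)COC(c3ccccc3)(c3ccccc3)c3ccccc3)C=C2OCC[Si](C)(C)C)C1(C)C | intermediate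
31 | 2-{[(1R,3S)-Cb]methyl}-5-{[(2R,3S)-3-methyl-4-(trityloxy)butan-2-yl]oxy}-3-[2-(trimethylsilyl)ethoxy]phenol | C=C(C)[C@@H]1C[C@H](Cc2c(O)cc(O[C@H](C)[C@@H](C)COC(c3ccccc3)(c3ccccc3)c3ccccc3)cc2OCC[Si](C)(C)C)C1(C)C | intermediate
32 | 1,3-bis[2-(trimethylsilyl)ethoxy]-2-{[(1R,3S)-Cb]methyl}-5-{[(2R,3S)-3-methyl-4-(trityloxy)butan-2-yl]oxy}benzene | C=C(C)[C@@H]1C[C@H](Cc2c(OCC[Si](C)(C)C)cc(O[C@H](C)[C@@H](C)COC(c3ccccc3)(c3ccccc3)c3ccccc3)cc2OCC[Si](C)(C)C)C1(C)C | intermediate
33 | (2S,3R)-3-(3,5-bis[2-(trimethylsilyl)ethoxy]-4-{[(1R,3S)-Cb]methyl}phenoxy)-2-methylbutan-1-ol | C=C(C)[C@@H]1C[C@H](Cc2c(OCC[Si](C)(C)C)cc(O[C@H](C)[C@@H](C)CO)cc2OCC[Si](C)(C)C)C1(C)C | intermediate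
34 | (2R,3R)-3-(3,5-bis[2-(trimethylsilyl)ethoxy]-4-{[(1R,3S)-Cb]methyl}phenoxy)-2-methylbutanal | C=C(C)[C@@H]1C[C@H](Cc2c(OCC[Si](C)(C)C)cc(O[C@H](C)[C@@H](C)C=O)cc2OCC[Si](C)(C)C)C1(C)C | intermediate
35 | (2R,3R)-3-(3,5-bis[2-(trimethylsilyl)ethoxy]-4-{[(1R,3S)-Cb]methyl}phenoxy)-2-methylbutanoic acid | C=C(C)[C@@H]1C[C@H](Cc2c(OCC[Si](C)(C)C)cc(O[C@H](C)[C@@H](C)C(=O)O)cc2OCC[Si](C)(C)C)C1(C)C | intermediate
36 | (2R,3R)-3-(3,5-bis[2-(trimethylsilyl)ethoxy]-4-{[(1R,3S)-Cb]methyl}phenoxy)-2-methylbutanoyl chloride | C=C(C)[C@@H]1C[C@H](Cc2c(OCC[Si](C)(C)C)cc(O[C@H](C)[C@@H](C)C(=O)Cl)cc2OCC[Si](C)(C)C)C1(C)C | intermediate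
37 | (2R,3R)-2,3-dimethyl-6-{[(1R,3S)-Cb]methyl}-5,7-bis[2-(trimethylsilyl)ethoxy]chroman-4-one | C=C(C)[C@@H]1C[C@H](Cc2c(OCC[Si](C)(C)C)cc3O[C@H](C)[C@@H](C)C(=O)c3c2OCC[Si](C)(C)C)C1(C)C | intermediate
38 | (2R,3R)-5,7-dihydroxy-2,3-dimethyl-6-{[(1R,3S)-Cb]methyl}chroman-4-one | C=C(C)[C@@H]1C[C@H](Cc2c(O)cc3O[C@H](C)[C@@H](C)C(=O)c3c2O)C1(C)C | intermediate
39 | (2R,3R)-5-hydroxy-2,3-dimethyl-6-{[(1R,3S)-Cb]methyl}-4-oxochroman-7-yl prop-2-ynoate | C=C(C)[C@@H]1C[C@H](Cc2c(OC(=O)C#C)cc3O[C@H](C)[C@@H](C)C(=O)c3c2O)C1(C)C | intermediate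
40 | coumarin: (2R,3R)-5-hydroxy-2,3-dimethyl-6-{[(1R,3S)-Cb]methyl}chroman-4-one fused at O7 and C8 to a pyran-2-one ring (O7–C(=O)–CH=CH–C8) | C=C(C)[C@@H]1C[C@H](Cc2c3OC(=O)C=Cc3c3O[C@H](C)[C@@H](C)C(=O)c3c2O)C1(C)C | intermediate
41 | dihydrocoumarin: (2R,3R)-5-hydroxy-2,3-dimethyl-6-{[(1R,3S)-Cb]methyl}chroman-4-one fused at O7 and C8 to a 3,4-dihydropyran-2-one ring with an (S)-CH(Ph) carbon on C8 (O7–C(=O)–CH2–CH(Ph)–C8) | C=C(C)[C@@H]1C[C@H](Cc2c3OC(=O)C[C@@H](c4ccccc4)c3c3O[C@H](C)[C@@H](C)C(=O)c3c2O)C1(C)C | intermediate
42 | methyl (3S)-3-[(2R,3R)-5,7-dihydroxy-2,3-dimethyl-6-{[(1R,3S)-Cb]methyl}-4-oxochroman-8-yl]-3-phenylpropanoate | C=C(C)[C@@H]1C[C@H](Cc2c(O)c([C@@H](CC(=O)OC)c3ccccc3)c3O[C@H](C)[C@@H](C)C(=O)c3c2O)C1(C)C | intermediate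
43 | methyl (3S)-3-[(2R,3R,6R)-6-{[(1R,3S)-Cb]methyl}-5-hydroxy-2,3-dimethyl-6-(3-methylbut-2-en-1-yl)-4,7-dioxo-3,4,6,7-tetrahydro-2H-chromen-8-yl]-3-phenylpropanoate | C=C(C)[C@@H]1C[C@H](C[C@@]2(CC=C(C)C)C(=O)C([C@@H](CC(=O)OC)c3ccccc3)=C3O[C@H](C)[C@@H](C)C(=O)C3=C2O)C1(C)C | intermediate
44 | (3S)-3-[(2R,3R,6R)-6-{[(1R,3S)-Cb]methyl}-5-hydroxy-2,3-dimethyl-6-(3-methylbut-2-en-1-yl)-4,7-dioxo-3,4,6,7-tetrahydro-2H-chromen-8-yl]-3-phenylpropanoic acid | C=C(C)[C@@H]1C[C@H](C[C@@]2(CC=C(C)C)C(=O)C([C@@H](CC(=O)O)c3ccccc3)=C3O[C@H](C)[C@@H](C)C(=O)C3=C2O)C1(C)C | target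

## Step count and risks

Total: 22 steps. Longest linear sequence: 17 steps (steps 1–4, 6, 11–22).

**Step 21 (proposed new method).** The most likely failure is poor facial discrimination at C6, because the ligand may not tell the two flanks of the planar nucleophile apart. Persistent O-prenylation, a second prenylation, or attack through the more hindered C2 are the next concerns. Fallback in known chemistry, from 42 back to 43: alkylation of 42 with prenyl bromide and NaOMe in MeOH at 0 °C, the classical dearomative C-prenylation of acylphloroglucinols, should give 43 together with its C6 epimer, methyl (3S)-3-[(2R,3R,6S)-6-{[(1R,3S)-Cb]methyl}-5-hydroxy-2,3-dimethyl-6-(3-methylbut-2-en-1-yl)-4,7-dioxo-3,4,6,7-tetrahydro-2H-chromen-8-yl]-3-phenylpropanoate F1. The diastereomers are separated by chromatography and 43 continues to step 22.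

**Step 11 (key step).** The most likely failure is loss of the ynol ether by retro-ene fragmentation before it is trapped, should photochemical opening of 17 be inefficient and heat be needed from the start. Acylation of the product phenol by the vinylketene is a second drain. The fallback sets out from 17 and 22 and rejoins the route at 32. Thermal benzannulation of 17 in toluene at 80 °C with (triisopropylsilyloxy)ethyne F2, a siloxyalkyne that has no retro-ene path, should give 2-{[(1R,3S)-Cb]methyl}-3-[2-(trimethylsilyl)ethoxy]-5-(triisopropylsilyloxy)phenol F3. Mitsunobu etherification of F3 with 9 gives the bis-TMSE triisopropylsilyl ether F4. Bu4NF at 0 °C removes only the aryl silyl ether and gives 3,5-bis[2-(trimethylsilyl)ethoxy]-4-{[(1R,3S)-Cb]methyl}phenol F5. In parallel, Mitsunobu inversion of 22 with 4-nitrobenzoic acid gives (2S,3S)-3-methyl-4-(trityloxy)butan-2-yl 4-nitrobenzoate F6, and methanolysis (K2CO3, MeOH) gives (2S,3S)-3-methyl-4-(trityloxy)butan-2-ol F7. Mitsunobu coupling of F5 with F7 forms the aryl ether with inversion and gives 32.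

**Step 15.** The most likely failures are protonation of the isopropenyl group with ring expansion if HCl escapes the pyridine trap, and fragmentation of the β-aryloxy acylium ion by loss of the phenol, which would also erode C2' and C3'. The fallback, from 35 back to 37, replaces the cationic closure by an anionic one. Coupling of 35 with MeNHOMe·HCl (EDC, iPr2NEt) gives the Weinreb amide, (2R,3R)-3-(aryloxy)-N-methoxy-N,2-dimethylbutanamide F8. One equivalent of NBS in MeCN at −40 °C gives the monobromide F9, a single isomer because the two positions ortho to the side-chain oxygen are equivalent. With n-BuLi in THF at −78 °C, bromine–lithium exchange and intramolecular acylation (Parham cyclisation) give 37.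

**Step 19.** The most likely failures are slow insertion, because C4 of the coumarin is peri to the ring-B oxygen, so that protodeboronation of the boronic acid wins, and eroded facial selectivity. Fallback from 38 to 41, bypassing 39 and 40: iminium-catalysed Friedel–Crafts alkylation and hemiacetalisation of 38 with cinnamaldehyde, using a diarylprolinol silyl ether chosen to give the (S)-centre, gives the (4S)-4-phenyl lactol F10, in which the lactone carbonyl of 41 is replaced by CH–OH. Ag2CO3 on Celite oxidises F10 to 41.

**Step 3.** The most likely failure is competing hydroboration of the isopropenyl group. The fallback, from 3 to 8, differentiates the two carbonyl groups instead of the two alkenes. Chemoselective Wittig reaction of the aldehyde of 3 with Ph3P=CHOMe gives 1-[(1R,3S)-3-(3-methoxyprop-2-en-1-yl)-2,2-dimethylcyclobutyl]ethanone F11. Methylenation of the ketone (Ph3PCH3Br, KOtBu) gives the enol ether diene F12. Mild hydrolysis (oxalic acid, wet THF) releases aldehyde 7, and NaClO2/NaH2PO4/2-methyl-2-butene gives 8.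

## Further compounds

F1 | step 21 | methyl (3S)-3-[(2R,3R,6S)-6-{[(1R,3S)-Cb]methyl}-5-hydroxy-2,3-dimethyl-6-(3-methylbut-2-en-1-yl)-4,7-dioxo-3,4,6,7-tetrahydro-2H-chromen-8-yl]-3-phenylpropanoate (C6 epimer of 43) | C=C(C)[C@@H]1C[C@H](C[C@]2(CC=C(C)C)C(=O)C([C@@H](CC(=O)OC)c3ccccc3)=C3O[C@H](C)[C@@H](C)C(=O)C3=C2O)C1(C)C
F2 | step 11 | (triisopropylsilyloxy)ethyne | C#CO[Si](C(C)C)(C(C)C)C(C)C
F3 | step 11 | 2-{[(1R,3S)-Cb]methyl}-3-[2-(trimethylsilyl)ethoxy]-5-(triisopropylsilyloxy)phenol | C=C(C)[C@@H]1C[C@H](Cc2c(O)cc(O[Si](C(C)C)(C(C)C)C(C)C)cc2OCC[Si](C)(C)C)C1(C)C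
F4 | step 11 | {3,5-bis[2-(trimethylsilyl)ethoxy]-4-{[(1R,3S)-Cb]methyl}phenoxy}triisopropylsilane | C=C(C)[C@@H]1C[C@H](Cc2c(OCC[Si](C)(C)C)cc(O[Si](C(C)C)(C(C)C)C(C)C)cc2OCC[Si](C)(C)C)C1(C)C
F5 | step 11 | 3,5-bis[2-(trimethylsilyl)ethoxy]-4-{[(1R,3S)-Cb]methyl}phenol | C=C(C)[C@@H]1C[C@H](Cc2c(OCC[Si](C)(C)C)cc(O)cc2OCC[Si](C)(C)C)C1(C)C
F6 | step 11 | (2S,3S)-3-methyl-4-(trityloxy)butan-2-yl 4-nitrobenzoate | O=C(O[C@@H](C)[C@@H](C)COC(c1ccccc1)(c1ccccc1)c1ccccc1)c1ccc(cc1)[N+](=O)[O-]
F7 | step 11 | (2S,3S)-3-methyl-4-(trityloxy)butan-2-ol | O[C@@H](C)[C@@H](C)COC(c1ccccc1)(c1ccccc1)c1ccccc1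
F8 | step 15 | (2R,3R)-3-(3,5-bis[2-(trimethylsilyl)ethoxy]-4-{[(1R,3S)-Cb]methyl}phenoxy)-N-methoxy-N,2-dimethylbutanamide | C=C(C)[C@@H]1C[C@H](Cc2c(OCC[Si](C)(C)C)cc(O[C@H](C)[C@@H](C)C(=O)N(C)OC)cc2OCC[Si](C)(C)C)C1(C)C
F9 | step 15 | (2R,3R)-3-(2-bromo-3,5-bis[2-(trimethylsilyl)ethoxy]-4-{[(1R,3S)-Cb]methyl}phenoxy)-N-methoxy-N,2-dimethylbutanamide | C=C(C)[C@@H]1C[C@H](Cc2c(OCC[Si](C)(C)C)cc(O[C@H](C)[C@@H](C)C(=O)N(C)OC)c(Br)c2OCC[Si](C)(C)C)C1(C)C
F10 | step 19 | (4S)-4-phenyl lactol corresponding to 41 (lactone C=O replaced by CH–OH, anomeric mixture) | C=C(C)[C@@H]1C[C@H](Cc2c3OC(O)C[C@@H](c4ccccc4)c3c3O[C@H](C)[C@@H](C)C(=O)c3c2O)C1(C)C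
F11 | step 3 | 1-[(1R,3S)-3-(3-methoxyprop-2-en-1-yl)-2,2-dimethylcyclobutyl]ethanone (E/Z mixture) | CC(=O)[C@@H]1C[C@H](CC=COC)C1(C)C
F12 | step 3 | (1R,3S)-1-(3-methoxyprop-2-en-1-yl)-2,2-dimethyl-3-(prop-1-en-2-yl)cyclobutane (E/Z mixture) | C=C(C)[C@@H]1C[C@H](CC=COC)C1(C)C
A1 | alternative 1 | ethyl 3-[(1S)-2,2-dimethyl-3-oxocyclobutyl]propanoate | O=C1C[C@H](CCC(=O)OCC)C1(C)C
A2 | alternative 1 | ethyl pent-4-enoate | C=CCCC(=O)OCC
A3 | alternative 1 | 1-(trans-2,5-dimethylpyrrolidin-1-yl)-2-methylpropan-1-one (one enantiomer; pyrrolidine stereocentres left unspecified in the SMILES) | CC1CCC(C)N1C(=O)C(C)C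
A4 | alternative 2 | 2-(trimethylsilyl)ethyl ester of 44 | C=C(C)[C@@H]1C[C@H](C[C@@]2(CC=C(C)C)C(=O)C([C@@H](CC(=O)OCC[Si](C)(C)C)c3ccccc3)=C3O[C@H](C)[C@@H](C)C(=O)C3=C2O)C1(C)C
A5 | alternative 2 | open-chain precursor of A4 (stereocentres as in 44): (2R,3R)-2,3-dimethyl-2,3-dihydropyran-4-one bearing at C6 the (S)-2-phenyl-3-[2-(trimethylsilyl)ethoxycarbonyl]propyl group and at C5 the 2-(Cb-methyl)-2-(methoxycarbonyl)-5-methylhex-4-enoyl group | C=C(C)[C@@H]1C[C@H](C[C@@](CC=C(C)C)(C(=O)OC)C(=O)C2=C(C[C@@H](CC(=O)OCC[Si](C)(C)C)c3ccccc3)O[C@H](C)[C@@H](C)C2=O)C1(C)C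
A6 | alternative 3 | ethyl 2-[(2R,3R)-5,7-dimethoxy-2-methyl-6-{[(1R,3S)-Cb]methyl}-4-oxochroman-3-yl]acetate (trans) | C=C(C)[C@@H]1C[C@H](Cc2c(OC)cc3O[C@H](C)[C@@H](CC(=O)OCC)C(=O)c3c2OC)C1(C)C
A7 | alternative 3 | ethyl (R,E)-4-(2-formyl-3,5-dimethoxy-4-{[(1R,3S)-Cb]methyl}phenoxy)pent-2-enoate | C=C(C)[C@@H]1C[C@H](Cc2c(OC)cc(O[C@H](C)/C=C/C(=O)OCC)c(C=O)c2OC)C1(C)C
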